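**Plan**

Ring A is the 3,4-dihydro-2H-pyran (O1, C2 methyl, C3 hydroxymethyl, C4 acetate arm, C5 ester, C6). The retrosynthesis cuts (a) the benzyl ethers and the ester C–O bond of the arm (carboxylate alkylation), after tying the C3 hydroxymethyl and the C4 arm back into a six-membered lactone, ring B; (b) O1–C2 and C4–C5 of ring A together; (c) the C=C of ring B (metathesis); (d) the C3–vinyl bond (epoxide opening).
Enabling feature: O1–C6=C5(CO2Me) is the enol ether of a formyl ester, a 1,3-dicarbonyl C,O-bis-nucleophile. C4 is β to the arm carbonyl (the Michael position of the ring B enoate) and C2 is a secondary ether carbon two atoms away, so C4–C3–C2 is a 1,3-bis-electrophile.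
Forward: epoxy alcohol, then 2-vinyl-1,3-diol, then acrylate mesylate, then ring B by metathesis, then ring A by a Michael/O-alkylation [3+3] annulation with sodium methyl formylacetate. Ring B is then opened, the carboxylate alkylated with the protected hydroxytyrosol bromide, and the benzyl groups removed.
Stereochemistry: C2 and C3 come from the Sharpless epoxide (C3 by inversion on opening, C2 by a second inversion in the ether closure); C4 comes from attack trans to the C3 arm on ring B.

Key step: step 7

Remark: the enolate geometry of 11 and 12 is mobile and is left unspecified in their SMILES; 12 is drawn after proton transfer to the formyl-ester enolate.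

**Route**

Step 1
Reactants: 1 (E)-but-2-en-1-ol
Product: 2 [(2S,3S)-3-methyloxiran-2-yl]methanol
Conditions: Ti(OiPr)4 (cat.), L-(+)-diethyl tartrate (cat.), tBuOOH, 4 Å sieves, CH2Cl2, −20 °C; non-aqueous work-up, distillation
Reagents that add atoms: tert-butyl hydroperoxide, CC(C)(C)OO
Why: Sharpless asymmetric epoxidation of a trans-disubstituted allylic alcohol, in which the L-(+)-tartrate/titanium complex delivers oxygen to one enantioface and sets both epoxide centres as (2S,3S).

Step 2
Reactants: 2 [(2S,3S)-3-methyloxiran-2-yl]methanol, 3 vinylmagnesium bromide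
Product: 4 (2R,3S)-2-ethenylbutane-1,3-diol
Conditions: CH2=CHMgBr (3 equiv), CuI (10 mol %), THF/Et2O, −30 to 0 °C; aqueous work-up; NaIO4 wash of the crude to cleave any 1,2-diol regioisomer
Reagents that add atoms: none
Why: Copper-catalysed Grignard opening of a 2,3-epoxy alcohol should take place mainly at C2 of the magnesium alkoxide with inversion (anti opening), which sets the vinyl-bearing centre and leaves the carbinol centre untouched.

Step 3
Reactants: 4 (2R,3S)-2-ethenylbutane-1,3-diol, 5 acryloyl chloride
Product: 6 (2R,3S)-2-ethenyl-3-hydroxybutyl prop-2-enoate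
Conditions: acryloyl chloride (1.05 equiv), 2,4,6-collidine, CH2Cl2, −78 °C
Reagents that add atoms: none
Why: Kinetic esterification of the primary over the secondary hydroxyl with an acid chloride and a hindered pyridine base at low temperature.

Step 4
Reactants: 6 (2R,3S)-2-ethenyl-3-hydroxybutyl prop-2-enoate
Product: 7 (2R,3S)-2-ethenyl-3-(methanesulfonyloxy)butyl prop-2-enoate
Conditions: MsCl, Et3N, CH2Cl2, 0 °C
Reagents that add atoms: methanesulfonyl chloride, CS(=O)(=O)Cl
Why: Standard sulfonylation at oxygen (retention at carbon) turns the secondary C–O bond into the leaving group for the later ether closure.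

Step 5
Reactants: 7 (2R,3S)-2-ethenyl-3-(methanesulfonyloxy)butyl prop-2-enoate
Product: 8 (5R)-5-[(1S)-1-(methanesulfonyloxy)ethyl]-5,6-dihydro-2H-pyran-2-one
Conditions: second-generation Grubbs catalyst RuCl2(=CHPh)(PCy3)(H2IMes) (5 mol %), CH2Cl2, 40 °C, high dilution
Reagents that add atoms: none
Why: Ring-closing metathesis of an acrylate with a monosubstituted alkene is the standard entry to 5,6-dihydro-2H-pyran-2-ones; loss of ethene drives it and the mesylate is inert to the ruthenium carbene.

Step 6
Reactants: 9 methyl acetate, 10 methyl formate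
Product: 11 sodium 3-methoxy-3-oxoprop-1-en-1-olate (sodium enolate of methyl formylacetate)
Conditions: NaH (1.0 equiv), MeOH (cat.), Et2O, 0 °C to rt; the salt is filtered off and dried
Reagents that add atoms: sodium hydride, [Na+].[H-]
Why: Crossed Claisen condensation, in which methyl formate (no α-hydrogen, the more electrophilic ester) acylates the acetate enolate and the product leaves the equilibrium as its insoluble sodium enolate.

Step 7
Reactants: 8 (5R)-5-[(1S)-1-(methanesulfonyloxy)ethyl]-5,6-dihydro-2H-pyran-2-one, 11 sodium 3-methoxy-3-oxoprop-1-en-1-olate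
Product: 13 methyl (1R,4aS,8aR)-1-methyl-6-oxo-4a,5,6,8a-tetrahydro-1H,8H-pyrano[3,4-c]pyran-4-carboxylate, via Michael adduct sodium enolate 12 (not isolated)
Conditions: 11 (1.5 equiv), 15-crown-5 (0.2 equiv), DMF, 0 to 40 °C
Reagents that add atoms: none
Why: Proposed new method: the carbon terminus of enolate 11 should add 1,4 to the cyclic enoate of 8, the resulting lactone enolate is quenched by the far more acidic formyl-ester C–H to give 12, and the enolate oxygen of 12 then displaces the secondary mesylate, so the C–C bond and the ring C–O bond form in one flask. The closest known reaction types are the Michael-initiated ring closure and the base-mediated [3+3] annulations of 1,3-dicarbonyl compounds with 1,3-bis-electrophiles (1,3-dihalides, Morita–Baylis–Hillman acetates) that give 3,4-dihydro-2H-pyrans by carbon-then-oxygen bond formation. Ring A closes in the 6-exo-tet mode by O-alkylation, since C-alkylation would need a four-membered ring. The Michael carbon is controlled by the adjacent stereocentre of 8 (attack trans to the 1-mesyloxyethyl arm, which is also the thermodynamic outcome of a reversible addition) and gives the trans ring fusion; the methyl-bearing carbon is set by SN2 inversion of the (S)-mesylate to the (R)-ether. The step needs carbon attack on the enoate before any substitution or elimination at the mesylate: the mesylate is secondary and β-branched, so intermolecular SN2 is slow, and the pre-formed enolate is a weak base used without any stronger base present.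

Step 8
Reactants: 14 4-(2-hydroxyethyl)benzene-1,2-diol (hydroxytyrosol)
Product: 15 2-[3,4-bis(benzyloxy)phenyl]ethan-1-ol
Conditions: BnBr (2.2 equiv), K2CO3, acetone, reflux
Reagents that add atoms: benzyl bromide, BrCc1ccccc1
Why: Williamson etherification in which carbonate deprotonates only the two phenols, so the aliphatic alcohol stays free.

Step 9
Reactants: 15 2-[3,4-bis(benzyloxy)phenyl]ethan-1-ol
Product: 16 4-(2-bromoethyl)-1,2-bis(benzyloxy)benzene
Conditions: CBr4, PPh3, CH2Cl2, 0 °C
Reagents that add atoms: tetrabromomethane, BrC(Br)(Br)Br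
Why: Appel bromination of a primary alcohol (SN2 on the alkoxyphosphonium ion), to which the aryl benzyl ethers are inert.

Step 10
Reactants: 13 methyl (1R,4aS,8aR)-1-methyl-6-oxo-4a,5,6,8a-tetrahydro-1H,8H-pyrano[3,4-c]pyran-4-carboxylate, 16 4-(2-bromoethyl)-1,2-bis(benzyloxy)benzene
Product: 18 methyl (2R,3R,4S)-4-{2-[2-(3,4-bis(benzyloxy)phenyl)ethoxy]-2-oxoethyl}-3-(hydroxymethyl)-2-methyl-3,4-dihydro-2H-pyran-5-carboxylate, via cesium carboxylate 17 (not isolated)
Conditions: CsOH·H2O (1.0 equiv), THF/H2O, 0 °C; evaporation, toluene azeotrope; then 16 (1.2 equiv), DMF, rt to 40 °C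
Reagents that add atoms: cesium hydroxide monohydrate, O.[OH-].[Cs+]
Why: Saponification should open the δ-lactone much faster than hydroxide attacks the vinylogous-carbonate methyl ester, and SN2 alkylation of the cesium carboxylate by the primary bromide forms the ester without activating the acid towards re-lactonisation by the free δ-hydroxyl.

Step 11
Reactants: 18 methyl (2R,3R,4S)-4-{2-[2-(3,4-bis(benzyloxy)phenyl)ethoxy]-2-oxoethyl}-3-(hydroxymethyl)-2-methyl-3,4-dihydro-2H-pyran-5-carboxylate
Product: 19 methyl (2R,3R,4S)-4-{2-[2-(3,4-dihydroxyphenyl)ethoxy]-2-oxoethyl}-3-(hydroxymethyl)-2-methyl-3,4-dihydro-2H-pyran-5-carboxylate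
Conditions: H2 (1 atm), 10% Pd/C, EtOAc, rt; filtration, concentration below 30 °C
Reagents that add atoms: none
Why: Hydrogenolysis of aryl benzyl ethers over palladium is fast under neutral conditions, whereas the trisubstituted push–pull enol-ether acrylate and the esters should be reduced slowly or not at all.

**Compound list**

1 | (E)-but-2-en-1-ol | C/C=C/CO | starting material
2 | [(2S,3S)-3-methyloxiran-2-yl]methanol | C[C@@H]1O[C@H]1CO | intermediate
3 | vinylmagnesium bromide | C=C[Mg]Br | starting material
4 | (2R,3S)-2-ethenylbutane-1,3-diol | C[C@H](O)[C@H](C=C)CO | intermediate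
5 | acryloyl chloride | C=CC(=O)Cl | starting material
6 | (2R,3S)-2-ethenyl-3-hydroxybutyl prop-2-enoate | C[C@H](O)[C@H](C=C)COC(=O)C=C | intermediate
7 | (2R,3S)-2-ethenyl-3-(methanesulfonyloxy)butyl prop-2-enoate | C[C@H](OS(C)(=O)=O)[C@H](C=C)COC(=O)C=C | intermediate
8 | (5R)-5-[(1S)-1-(methanesulfonyloxy)ethyl]-5,6-dihydro-2H-pyran-2-one | C[C@H](OS(C)(=O)=O)[C@H]1COC(=O)C=C1 | intermediate
9 | methyl acetate | COC(C)=O | starting material
10 | methyl formate | COC=O | starting material
11 | sodium 3-methoxy-3-oxoprop-1-en-1-olate | COC(=O)C=C[O-].[Na+] | intermediate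
12 | sodium 3-methoxy-2-[(4S,5R)-5-[(1S)-1-(methanesulfonyloxy)ethyl]-2-oxooxan-4-yl]-3-oxoprop-1-en-1-olate (Michael adduct, not isolated) | COC(=O)C(=C[O-])[C@H]1CC(=O)OC[C@@H]1[C@H](C)OS(C)(=O)=O.[Na+] | intermediate
13 | methyl (1R,4aS,8aR)-1-methyl-6-oxo-4a,5,6,8a-tetrahydro-1H,8H-pyrano[3,4-c]pyran-4-carboxylate (trans-fused; ring A enol ether, ring B lactone) | COC(=O)C1=CO[C@H](C)[C@H]2COC(=O)C[C@H]12 | intermediate
14 | 4-(2-hydroxyethyl)benzene-1,2-diol (hydroxytyrosol) | OCCc1ccc(O)c(O)c1 | starting material
15 | 2-[3,4-bis(benzyloxy)phenyl]ethan-1-ol | OCCc1ccc(OCc2ccccc2)c(OCc2ccccc2)c1 | intermediate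
16 | 4-(2-bromoethyl)-1,2-bis(benzyloxy)benzene | BrCCc1ccc(OCc2ccccc2)c(OCc2ccccc2)c1 | intermediate
17 | cesium 2-[(2R,3R,4S)-3-(hydroxymethyl)-5-(methoxycarbonyl)-2-methyl-3,4-dihydro-2H-pyran-4-yl]acetate (not isolated) | COC(=O)C1=CO[C@H](C)[C@@H](CO)[C@@H]1CC(=O)[O-].[Cs+] | intermediate
18 | methyl (2R,3R,4S)-4-{2-[2-(3,4-bis(benzyloxy)phenyl)ethoxy]-2-oxoethyl}-3-(hydroxymethyl)-2-methyl-3,4-dihydro-2H-pyran-5-carboxylate | COC(=O)C1=CO[C@H](C)[C@@H](CO)[C@@H]1CC(=O)OCCc1ccc(OCc2ccccc2)c(OCc2ccccc2)c1 | intermediate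
19 | methyl (2R,3R,4S)-4-{2-[2-(3,4-dihydroxyphenyl)ethoxy]-2-oxoethyl}-3-(hydroxymethyl)-2-methyl-3,4-dihydro-2H-pyran-5-carboxylate | COC(=O)C1=CO[C@H](C)[C@@H](CO)[C@@H]1CC(=O)OCCc1ccc(O)c(O)c1 | target

**Step count and risks**

Total step count: 11. Longest linear sequence: 8 steps (steps 1, 2, 3, 4, 5, 7, 10, 11).

Steps most likely to fail:

1. Step 7 (proposed new method). The Michael addition may be too slow or too reversible to feed the ring closure. The weakly basic enolate may instead remove the γ-hydrogen of the enoate and expel the mesylate (vinylogous elimination), after which the nucleophile would add at the wrong terminus. Fallback, from 8 back to 13, using known reaction types in separate steps: the lithium enolate of commercial methyl 3,3-dimethoxypropanoate (LiN(iPr)2, THF, −78 °C, pre-formed) is added 1,4 to 8, trans to the side arm, to give methyl 3,3-dimethoxy-2-[(4S,5R)-5-[(1S)-1-(methanesulfonyloxy)ethyl]-2-oxooxan-4-yl]propanoate F1. Aqueous trifluoroacetic acid then hydrolyses the acetal to the formyl ester, present as its enol methyl 3-hydroxy-2-[(4S,5R)-5-[(1S)-1-(methanesulfonyloxy)ethyl]-2-oxooxan-4-yl]prop-2-enoate F2. K2CO3 in acetonitrile closes ring A by intramolecular 6-exo-tet O-alkylation of the β-dicarbonyl enolate with inversion, giving 13. In this sequence the saturated lactone carries no γ-hydrogen that could trigger the elimination.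

2. Step 10. The lactone may re-close with loss of the newly attached alcohol during alkylation or work-up, or hydroxide may attack the enol-ether ester. Fallback, from 13 (through 17) back to 18, protecting the hydroxyl and activating the acid instead: 17 is silylated with tBuMe2SiCl/imidazole in DMF to tert-butyldimethylsilyl 2-[(2R,3R,4S)-3-({[tert-butyl(dimethyl)silyl]oxy}methyl)-5-(methoxycarbonyl)-2-methyl-3,4-dihydro-2H-pyran-4-yl]acetate F3. The silyl ester alone is cleaved with K2CO3 in aqueous methanol to 2-[(2R,3R,4S)-3-({[tert-butyl(dimethyl)silyl]oxy}methyl)-5-(methoxycarbonyl)-2-methyl-3,4-dihydro-2H-pyran-4-yl]acetic acid F4, which cannot lactonise. Carbodiimide esterification (EDC·HCl, DMAP, CH2Cl2) with alcohol 15 gives methyl (2R,3R,4S)-4-{2-[2-(3,4-bis(benzyloxy)phenyl)ethoxy]-2-oxoethyl}-3-({[tert-butyl(dimethyl)silyl]oxy}methyl)-2-methyl-3,4-dihydro-2H-pyran-5-carboxylate F5, and HF·pyridine in THF removes the silyl ether to give 18.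

3. Step 2. The vinyl group may attack the methyl-bearing epoxide carbon instead of C2, giving the 1,2-diol. Fallback, from 2 back to 4, enforcing regiochemistry electronically through the glycidic ester: 2 is oxidised (RuCl3 cat., NaIO4, MeCN/EtOAc/H2O) to (2R,3S)-3-methyloxirane-2-carboxylic acid F6 and esterified (MeI, KHCO3, DMF) to methyl (2R,3S)-3-methyloxirane-2-carboxylate F7. (CH2=CH)2CuLi in THF at −78 °C opens F7 at the carbon α to the ester with inversion, giving methyl (2S,3S)-2-ethenyl-3-hydroxybutanoate F8, and LiAlH4 reduction gives 4.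

Further compounds
F1 | step 7 | methyl 3,3-dimethoxy-2-[(4S,5R)-5-[(1S)-1-(methanesulfonyloxy)ethyl]-2-oxooxan-4-yl]propanoate | COC(OC)C(C(=O)OC)[C@H]1CC(=O)OC[C@@H]1[C@H](C)OS(C)(=O)=O
F2 | step 7 | methyl 3-hydroxy-2-[(4S,5R)-5-[(1S)-1-(methanesulfonyloxy)ethyl]-2-oxooxan-4-yl]prop-2-enoate | COC(=O)C(=CO)[C@H]1CC(=O)OC[C@@H]1[C@H](C)OS(C)(=O)=O
F3 | step 10 | tert-butyldimethylsilyl 2-[(2R,3R,4S)-3-({[tert-butyl(dimethyl)silyl]oxy}methyl)-5-(methoxycarbonyl)-2-methyl-3,4-dihydro-2H-pyran-4-yl]acetate | COC(=O)C1=CO[C@H](C)[C@@H](CO[Si](C)(C)C(C)(C)C)[C@@H]1CC(=O)O[Si](C)(C)C(C)(C)C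
F4 | step 10 | 2-[(2R,3R,4S)-3-({[tert-butyl(dimethyl)silyl]oxy}methyl)-5-(methoxycarbonyl)-2-methyl-3,4-dihydro-2H-pyran-4-yl]acetic acid | COC(=O)C1=CO[C@H](C)[C@@H](CO[Si](C)(C)C(C)(C)C)[C@@H]1CC(=O)O
F5 | step 10 | methyl (2R,3R,4S)-4-{2-[2-(3,4-bis(benzyloxy)phenyl)ethoxy]-2-oxoethyl}-3-({[tert-butyl(dimethyl)silyl]oxy}methyl)-2-methyl-3,4-dihydro-2H-pyran-5-carboxylate | COC(=O)C1=CO[C@H](C)[C@@H](CO[Si](C)(C)C(C)(C)C)[C@@H]1CC(=O)OCCc1ccc(OCc2ccccc2)c(OCc2ccccc2)c1
F6 | step 2 | (2R,3S)-3-methyloxirane-2-carboxylic acid | C[C@@H]1O[C@H]1C(=O)O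
F7 | step 2 | methyl (2R,3S)-3-methyloxirane-2-carboxylate | C[C@@H]1O[C@H]1C(=O)OC
F8 | step 2 | methyl (2S,3S)-2-ethenyl-3-hydroxybutanoate | C[C@H](O)[C@H](C=C)C(=O)OC
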